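## Structural features

The target is a germacrane-type sesquiterpene lactone: a ten-membered carbocycle (C1–C10) spanned by an ether oxygen between C1 and C4, so that C1, C2, C3, C4 and that oxygen form a cis-2,5-disubstituted tetrahydrofuran (an 11-oxabicyclo[6.2.1]undecane core). A butenolide made of C6, C7, C11, C12 and the lactone oxygen is fused at C6–C7. Its C7=C11 bond is tetrasubstituted, C11 carries the acetoxymethyl carbon C13, and C6 is an enol carbon joined to C5 by an exocyclic double bond in which C4 and C7 are cis. Four ring stereocentres are present: the ether carbons C1 (S) and the fully substituted C4 (R), the tertiary carbinol C10 (R) directly bonded to C1, and the acyloxy carbon C8 (S), which stands 1,3-syn to C10 across the C9 methylene. A fifth centre (S) lies in the 2-methyloxirane-2-carboxylate on O8. The fragile groups are the enol lactone (an acylating agent toward nucleophiles and base), the allylic acetate at C13, the epoxy ester, and any C6 carbonyl intermediate, which has a β-oxygen on each side (C4 and C8). The real difficulty is the oxygen-bridged ten-membered ring with its quaternary ether carbon and two ring double bonds, and after it the regioselective annulation of the butenolide onto C6/C7. The plan exploits that C10, C1, C2, C3, C4, C5 and the bridging oxygen are a 7-oxabicyclo[2.2.1]heptane as soon as C5 and C10 are joined: the macrocycle is that bicycle with C5–C10 broken and C6–C9 inserted, which is what a [3,3] shift of an alkynyl/alkenyl carbinol delivers.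

## Logic of the disconnections

38 ⇒ 33 + 36. The ester C–O bond at O8 is cut last in the analysis (formed last in the synthesis) because the epoxy ester is the group least tolerant of acid and nucleophiles and its stereocentre is independent of the core. This removes one stereocentre and the most sensitive function from every earlier intermediate. The forward acylation must pick the secondary C8 hydroxyl over the tertiary C10 hydroxyl and spare the enol lactone and the allylic acetate.

33 ⇒ 32 ⇒ 30 ⇒ 26 + 28. The lactone C12–O bond and the C7=C11 bond are cut: a γ-ylidenebutenolide is the cyclodehydration product of a 1,4-keto ester, and C11–C13 with the acetate already in place come from 28. This uncovers a plain macrocyclic ketone. The forward steps need enolisation of 26 toward C7 and not C5, survival of both β-oxygens, and a cyclic protecting group on O8/O10 so that the C8 hydroxyl cannot compete for C12.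

26 ⇒ 25 ⇒ 24. These are functional-group changes only: the ketone is traced to the enol ether that the key step leaves at C5=C6 and that doubles as ketone protection in the steps before. The forward cleavage has to liberate a β-hydroxy ketone without retro-aldol or elimination.

24 ⇒ 23 ⇒ 22. The C8–O bond and one C9–H bond are removed, leading back to the C8=C9 alkene through the epoxy alcohol. The cut is made here because the C10 hydroxyl can direct first the oxidant and then the hydride, which ties the configuration of C8 to C10. The demand is syn delivery of oxygen and tolerance of the electron-rich enol ether.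

22 ⇒ 21. The C10–CH3 bond is cut to give an α-alkoxy enone. This removes the C10 stereocentre; the forward addition must be 1,2 and must occur through a chelate with the ether oxygen on C1.

21 ⇒ 18. This is the strategic retro-[3,3] step: C5–C10 is reconnected and C7–C8 is cut. The ten-membered ring and both ring alkenes collapse to a compact bicycle whose only controlling stereocentres are the two bridgeheads. The forward step needs the two arms cis on the exo face, alkoxide acceleration, and a rate that beats fragmentation.

18 ⇒ 17 ⇒ 15 ⇒ 14 ⇒ 13 ⇒ 12. The enol ether is traced to an acetyl group and that to the ester (C6–C7 bond cut), with the hydroxyl and the alkyne terminus carried as trimethylsilyl derivatives. The masking is chosen because a free β-hydroxy ketone would be open to retro-aldol cleavage of the very bond the key step is meant to break. The forward demand is kinetic enolisation at the methyl group.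

12 ⇒ 8 + 9. The bond between the carbinol carbon and the alkyne is cut. This gives a keto ester and a two-carbon nucleophile; the addition has to reach the exo face of an enolisable β-keto ester, which calls for a weakly basic organometallic.

8 ⇒ 7 ⇒ 6 ⇒ 5 ⇒ 3 ⇒ 1 + 2. The ketone is traced through its ketal to a vinyl bromide, and the two ring bonds at the bridgeheads are cut in a Diels–Alder sense. Two cheap components result. The cycloaddition must place bromine next to the unsubstituted bridgehead, and because it is racemic a resolution (7 to 8) is required.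

36 ⇒ 34 and 28 ⇒ 27. The side-chain acid is an oxidation-level change of a commercial epoxy alcohol, and the keto ester comes from a C–O displacement on a bromide.

## Other disconnections considered

Alternative 1: The cut is the C3–C4 bond of the tetrahydrofuran. In the forward sense Rh2(OAc)4 would decompose diazoketone A1, whose C1 oxygen carries a lactate-derived secondary alkyl group, and the carbenoid would insert into the C4–H bond next to the ether oxygen with retention, giving tetrahydrofuranone A2.
- In its favour: C4 comes from the chiral pool and C1 and C10 can be set by asymmetric catalysis, so no resolution is needed. On absolute stereocontrol this alternative is better than the chosen plan, which discards half of the keto ester. Insertion α to an ether oxygen with retention is a dependable way to a fully substituted ether carbon.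
- Against it here: A2 solves only the five-membered ring. The ten-membered ring, both ring alkenes and the butenolide all remain, so four further ring bonds and a medium-ring closure are still required. The C2 carbonyl of A2 is not in the target and must be removed. Oxonium ylide formation and insertion into the benzylic C–H bonds could compete.
- Comparison: on mechanism the two key steps are comparably well founded. On structure the chosen plan forms the hardest feature (the bridged macrocycle) in its key step, while this one defers it. On step economy the chosen plan should be clearly shorter.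

Alternative 2: The cut is C6–C7, with the ether bridge formed afterwards. CrCl2 with catalytic NiCl2 would convert the vinyl iodide of A3 into a vinylchromium species that adds to the enal (Nozaki–Hiyama–Kishi closure) to give the ten-membered allylic alcohol A4; two epoxides would then be opened in a cascade to form the 1,4-ether, the C10 hydroxyl and the enol lactone.
- In its favour: A4 already carries C11–C13 with the acetate, so no late functionalisation of C7 is needed. On this point it is better than the chosen plan, whose C7 aldol is a weak spot. C1, C8 and C10 could come from catalytic asymmetric epoxidation, again avoiding a resolution. The C6 configuration is irrelevant.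
- Against it here: a ten-membered ring must be closed end to end under high dilution with a large excess of a toxic divalent chromium salt. A tetrasubstituted vinyl iodide of defined geometry is hard to make, and its allylic acetate could ionise under nickel catalysis. The later cascade has to control two epoxide openings, an oxidation at C6 and the enol lactone geometry at once.
- Comparison: on step economy it could equal the chosen plan if the cascade worked as drawn. On mechanism the chosen ring expansion is unimolecular, driven by strain release and free of dilution constraints, which makes it the safer ring-forming event.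

Alternative 3: The cuts are C8–C9 and O–C10. A nitrile oxide generated from furyl aldoxime A5 would add across the isopropenyl group on C1 and close the ten-membered ring together with an isoxazoline, giving A6.
- In its favour: the ring-forming step would also create the C10 carbinol oxygen and place C8 at the ketone oxidation level, so the 1,3-oxygen pattern that costs the chosen plan three steps arrives at once. On this point it is better. The lactone carbons are carried as a silylfuran from the start, which avoids the C7 aldol. Like the chosen plan it builds the ring by a pericyclic process; in that respect the two are equal.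
- Against it here: it is an end-to-end closure of a medium ring, so nitrile oxide dimerisation would compete and dilution is needed. The face selectivity at C10 rests only on the neighbouring C1 centre. After N–O cleavage the C8 ketone must be reduced syn to C10, the furan oxidised to the butenolide, and the C5=C6 unsaturation introduced by a further oxidation.
- Comparison: step count should be similar. The chosen plan is preferred because its ring formation is a strain-driven ring enlargement with the geometry fixed by a rigid bicycle, and because the C10 and C8 centres are then set by two directed, well-precedented reactions.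

Key step: step 12

Assumptions: 2, 9, 27 and 34 are taken as purchasable. Racemic compounds 3 to 7 are drawn as the enantiomer that is carried on after step 5. Positions in the macrocyclic series are given in germacrane numbering.

## Steps

Step 1
Reactants: 1 2-methylfuran; 2 methyl 3-bromopropiolate
Product: 3 rac-methyl 3-bromo-1-methyl-7-oxabicyclo[2.2.1]hepta-2,5-diene-2-carboxylate
Conditions: 1 (excess), PhMe, 80 °C, sealed vessel
Reagents that add atoms: none
Why: Diels–Alder cycloaddition of the electron-rich furan to the activated bromoalkyne; the unsubstituted furan α-carbon, the more nucleophilic terminus, bonds to the bromine-bearing β-carbon of the ynoate, so the ester ends next to the methyl bridgehead and bromine next to the hydrogen bridgehead. Both bridgehead centres form here, as a racemate.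

Step 2
Reactants: 3 rac-bromodiene ester
Product: 5 rac-methyl 3,3-dimethoxy-1-methyl-7-oxabicyclo[2.2.1]hept-5-ene-2-carboxylate (C2 epimers; exo ester drawn), via methoxy diene ester 4 (not isolated)
Conditions: NaOMe, MeOH, 0 °C to rt
Reagents that add atoms: sodium methoxide (C[O-].[Na+]); methanol (CO)
Why: Addition–elimination of methoxide at the β-bromoacrylate gives the vinylogous carbonate 4, and a second conjugate addition with protonation at C2 gives the ketal, which masks the future C10 ketone while the strained diene is still present. C2 forms as an epimer mixture and stays labile until step 4.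

Step 3
Reactants: 5 rac-unsaturated ketal ester
Product: 6 rac-methyl 3,3-dimethoxy-1-methyl-7-oxabicyclo[2.2.1]heptane-2-carboxylate
Conditions: H2 (1 atm), Pd/C, EtOAc, rt
Reagents that add atoms: none
Why: Heterogeneous hydrogenation of the strained disubstituted alkene from the exo face; saturating before ketal hydrolysis removes the path by which an unsaturated β-keto ester would open its oxygen bridge and aromatise.

Step 4
Reactants: 6 rac-saturated ketal ester
Product: 7 rac-methyl 1-methyl-3-oxo-7-oxabicyclo[2.2.1]heptane-2-exo-carboxylate
Conditions: 6 M HCl, THF, 40 °C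
Reagents that add atoms: water (O)
Why: Acid hydrolysis of the dimethyl ketal; strong acid is needed because the bridge oxygen destabilises the oxocarbenium ion. The β-keto ester α-carbon equilibrates under these conditions and the exo ester is expected to prevail.

Step 5
Reactants: 7 rac-keto ester
Product: 8 methyl (1R,2R,4S)-1-methyl-3-oxo-7-oxabicyclo[2.2.1]heptane-2-carboxylate
Conditions: NADPH-dependent ketoreductase (chosen from a screening panel), NADP+ (cat.), i-PrOH, phosphate buffer pH 7, 30 °C, stopped near half conversion
Reagents that add atoms: none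
Why: Enzymatic kinetic resolution by enantiomer-selective carbonyl reduction: the enantiomers differ at both bridgeheads and cannot interconvert, so the enzyme reduces one and leaves the other. The recovered (1R,4S) ketone carries the bridgeheads that become C4 and C1 of the target and fixes the absolute configuration of the route.

Step 6
Reactants: 8 (1R,2R,4S)-keto ester; 9 ethynyltrimethylsilane
Product: 12 methyl (1R,4S)-3-endo-hydroxy-1-methyl-3-exo-[(trimethylsilyl)ethynyl]-7-oxabicyclo[2.2.1]heptane-2-exo-carboxylate, via lithium acetylide 10 (not isolated), via cerium acetylide 11 (not isolated)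
Conditions: 9, n-BuLi, THF, −78 °C; CeCl3, −78 °C; then 8, −78 °C; aq. NH4Cl
Reagents that add atoms: none
Why: Organocerium 1,2-addition: the weakly basic cerium acetylide adds to the ketone of the enolisable β-keto ester instead of deprotonating it. Attack on the exo face (the endo face is screened by the two-carbon bridge) places the alkyne exo and the hydroxyl endo, trans to the exo ester arm.

Step 7
Reactants: 12 hydroxy ester
Product: 13 methyl (1R,4S)-1-methyl-3-exo-[(trimethylsilyl)ethynyl]-3-endo-(trimethylsilyloxy)-7-oxabicyclo[2.2.1]heptane-2-exo-carboxylate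
Conditions: Me3SiOTf, 2,6-lutidine, CH2Cl2, −78 to 0 °C
Reagents that add atoms: trimethylsilyl trifluoromethanesulfonate (C[Si](C)(C)OS(=O)(=O)C(F)(F)F)
Why: Silylation of the tertiary alcohol with a silyl triflate; capping the hydroxyl prevents retro-aldol cleavage once a ketone sits β to it (steps 9 and 10) and lets both trimethylsilyl groups be removed together in step 11.

Step 8
Reactants: 13 silyl ether ester
Product: 14 (1R,4S)-N-methoxy-N,1-dimethyl-3-exo-[(trimethylsilyl)ethynyl]-3-endo-(trimethylsilyloxy)-7-oxabicyclo[2.2.1]heptane-2-exo-carboxamide
Conditions: MeNH(OMe)·HCl, i-PrMgCl, THF, −20 to 0 °C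
Reagents that add atoms: N,O-dimethylhydroxylamine hydrochloride (CNOC.Cl)
Why: Weinreb amide formation from the ester with the chloromagnesium amide of N,O-dimethylhydroxylamine; this small, strongly nucleophilic amide is chosen because the ester is flanked by two fully substituted carbons.

Step 9
Reactants: 14 Weinreb amide
Product: 15 1-[(1R,4S)-1-methyl-3-exo-[(trimethylsilyl)ethynyl]-3-endo-(trimethylsilyloxy)-7-oxabicyclo[2.2.1]hept-2-exo-yl]ethanone
Conditions: MeMgBr, THF, 0 °C; aq. NH4Cl
Reagents that add atoms: methylmagnesium bromide (C[Mg]Br)
Why: Grignard addition to the Weinreb amide stops at the chelated tetrahedral intermediate and gives the methyl ketone on work-up. The exo acetyl arm is also the thermodynamically preferred epimer, because the endo face of that carbon is flanked by the endo silyloxy group.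

Step 10
Reactants: 15 methyl ketone
Product: 17 (1S,4R)-4-methyl-3-exo-[1-(triisopropylsilyloxy)vinyl]-2-exo-[(trimethylsilyl)ethynyl]-2-endo-(trimethylsilyloxy)-7-oxabicyclo[2.2.1]heptane, via lithium enolate 16 (not isolated)
Conditions: LiN(i-Pr)2, THF, −78 °C; i-Pr3SiOTf, −78 to 0 °C
Reagents that add atoms: triisopropylsilyl trifluoromethanesulfonate (CC(C)[Si](C(C)C)(C(C)C)OS(=O)(=O)C(F)(F)F)
Why: Kinetic deprotonation at the methyl group (the ring α-hydrogen is flanked by two fully substituted carbons) and O-silylation of the enolate give the 1-silyloxyvinyl arm. The bulky triisopropylsilyl group is chosen to survive steps 11 to 15 and to resist O-to-O silyl transfer in step 12.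

Step 11
Reactants: 17 tris-silylated enol ether
Product: 18 (1S,2R,3S,4R)-2-ethynyl-4-methyl-3-[1-(triisopropylsilyloxy)vinyl]-7-oxabicyclo[2.2.1]heptan-2-ol (2-exo-ethynyl and 3-exo-vinyl)
Conditions: K2CO3, MeOH, 0 °C to rt
Reagents that add atoms: none
Why: Base-mediated methanolysis removes the alkynyl C-silyl group and the tertiary O-silyl group in one operation while the hindered triisopropylsilyl enol ether is retained, so the rearrangement substrate is released only when it is needed.

Step 12
Reactants: 18 ethynyl carbinol with exo silyloxyvinyl arm
Product: 21 (1S,3Z,6E,8R)-8-methyl-6-(triisopropylsilyloxy)-11-oxabicyclo[6.2.1]undeca-3,6-dien-2-one [(1S,4R,5E,8Z)-1,4-epoxy-6-(triisopropylsilyloxy)-11,12,13-trinorgermacra-5,8-dien-10-one], via potassium alkoxide 19 (not isolated), via potassium allenolate 20 (not isolated)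
Conditions: KN(SiMe3)2 (1.1 equiv), 18-crown-6, THF, −78 °C to rt; aq. NH4Cl at −78 °C
Reagents that add atoms: none
Why: Deprotonation gives the potassium alkoxide, the crown ether strips the cation, and the bare alkoxide accelerates the [3,3] shift of the 3-oxido-1,5-enyne (anionic oxy-Cope rearrangement). C7 of the silyloxyvinyl arm bonds to the alkyne terminus C8 while the C5–C10 bond breaks, giving the allenolate, which is protonated at C9 on quench to the conjugated cis-enone. The closest known reaction type is the anionic oxy-Cope ring expansion of 1-alkynyl-2-alkenylcycloalkanols, a four-carbon ring enlargement. The ten-membered carbocycle is not closed end to end: it arises by enlargement of the six-membered ring C10–C1–C2–C3–C4–C5 through a boat-like six-centre array that the cis-exo arms on the rigid bicycle are forced to adopt, and the tetrahydrofuran ring is carried through unchanged. No stereocentre is created: the bridgeheads C1 and C4 are untouched and C5 becomes trigonal. The C5=C6 geometry (C4 cis to C7) follows from the boat array, in which the silyloxy group points away from the C4 methyl group, and the other geometry would put a trans double bond into the bridged ring. The selectivity needed is rearrangement over loss of acetylide from the propargylic alkoxide and over silyl migration from the enol oxygen to the alkoxide; relief of bicyclic strain, the eclipsed cis arms and the bulk of the silyl group favour the [3,3] path. Only a slight excess of a soluble amide base is used, because an excess of a hydride base would also remove the acidic alkyne hydrogen and the resulting dianion has no productive [3,3] pathway.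

Step 13
Reactants: 21 bridged cyclodecadienone
Product: 22 (1S,4R,5E,8Z,10R)-1,4-epoxy-6-(triisopropylsilyloxy)-11,12,13-trinorgermacra-5,8-dien-10-ol
Conditions: MeMgBr, CH2Cl2, −78 °C
Reagents that add atoms: methylmagnesium bromide (C[Mg]Br)
Why: Chelation-controlled 1,2-addition: magnesium bridges the C10 carbonyl and the ether oxygen on C1 (Cram chelate, favoured in a non-coordinating solvent) and methyl adds on the side of the C1 hydrogen, which gives the 10R carbinol. The enol ether keeps C6 out of reach of the Grignard reagent.

Step 14
Reactants: 22 tertiary allylic alcohol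
Product: 23 (1S,4R,5E,8R,9R,10S)-1,4:8,9-diepoxy-6-(triisopropylsilyloxy)-11,12,13-trinorgermacr-5-en-10-ol (epoxide syn to the C10 hydroxyl)
Conditions: VO(acac)2 (cat.), t-BuOOH, CH2Cl2, 0 °C to rt
Reagents that add atoms: tert-butyl hydroperoxide (CC(C)(C)OO)
Why: Hydroxyl-directed epoxidation: the vanadate ester of the tertiary allylic alcohol delivers oxygen to the face of the cis C8=C9 bond on which the C10 oxygen lies, so that the C8 and C10 oxygens end syn. Binding to the alcohol makes the allylic alkene far more reactive than the remote enol ether.

Step 15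
Reactants: 23 epoxy alcohol
Product: 24 (1S,4R,5E,8S,10R)-1,4-epoxy-6-(triisopropylsilyloxy)-11,12,13-trinorgermacr-5-ene-8,10-diol
Conditions: NaAlH2(OCH2CH2OMe)2 (Red-Al), THF, 0 °C to rt; aq. potassium sodium tartrate
Reagents that add atoms: none
Why: Intramolecular hydride delivery from the alkoxyaluminate opens the 2,3-epoxy alcohol at C9, the carbon next to the carbinol, and leaves the oxygen on C8 with its configuration unchanged (1,3-diol formation). The silyl enol ether is inert to hydride and keeps C6 at the ketone oxidation level.

Step 16
Reactants: 24 diol enol ether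
Product: 25 (1S,4R,8S,10R)-1,4-epoxy-8,10-dihydroxy-11,12,13-trinorgermacran-6-one
Conditions: Bu4NF, AcOH (1:1), THF, 0 °C
Reagents that add atoms: none
Why: Fluoride cleaves the Si–O bond of the enol ether and the buffer protonates the enolate at once, which avoids retro-aldol cleavage or β-elimination of the new β-hydroxy ketone.

Step 17
Reactants: 25 keto diol
Product: 26 (1S,4R,8S,10R)-8,10-(di-tert-butylsilylenedioxy)-1,4-epoxy-11,12,13-trinorgermacran-6-one
Conditions: t-Bu2Si(OTf)2, 2,6-lutidine, CH2Cl2, 0 °C
Reagents that add atoms: di-tert-butylsilyl bis(trifluoromethanesulfonate) (CC(C)(C)[Si](OS(=O)(=O)C(F)(F)F)(OS(=O)(=O)C(F)(F)F)C(C)(C)C)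
Why: Cyclic silylene formation on the syn-1,3-diol; it ties up both hydroxyls, so that the C8 hydroxyl cannot later lactonise onto C12 and the C10 carbinol cannot eliminate or add to C6, and it withstands amide base and anhydrous acid.

Step 18
Reactants: 27 ethyl bromopyruvate
Product: 28 ethyl 3-acetoxy-2-oxopropanoate
Conditions: KOAc, MeCN, 0 °C to rt
Reagents that add atoms: potassium acetate (CC(=O)[O-].[K+])
Why: SN2 displacement of the α-bromo ketone by acetate gives the C11–C13 building block with the acetate already in place.

Step 19
Reactants: 26 silylene-protected ketone; 28 ethyl 3-acetoxy-2-oxopropanoate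
Product: 30 ethyl (1S,4R,8S,10R)-13-acetoxy-8,10-(di-tert-butylsilylenedioxy)-1,4-epoxy-11-hydroxy-6-oxogermacran-12-oate (epimer mixture at C7 and C11), via lithium C6–C7 enolate 29 (not isolated)
Conditions: LiN(i-Pr)2, THF, −78 °C; then 28, −78 °C; AcOH
Reagents that add atoms: none
Why: Directed aldol addition of a lithium enolate to an α-keto ester, whose ketone is the most electrophilic carbonyl present. Kinetic deprotonation is expected at C7: both α-carbons carry a β-oxygen, but C5 is in addition neopentylic (next to the fully substituted C4), and at −78 °C the silyloxy group on C8 is not eliminated. The new centres at C7 and C11 form as a mixture and are removed in step 20.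

Step 20
Reactants: 30 aldol adduct
Product: 32 (1S,4R,5E,8S,10R)-13-acetoxy-8,10-(di-tert-butylsilylenedioxy)-1,4-epoxygermacra-5,7(11)-dien-12,6-olide, via alkylidene keto ester 31 (not isolated)
Conditions: camphorsulfonic acid (cat.), PhMe, 5 Å MS, 80 °C
Reagents that add atoms: none
Why: Acid-catalysed cyclodehydration of a γ-keto α-hydroxy ester: loss of water through the enol gives the tetrasubstituted C7=C11 alkene, and the C6 enol oxygen then displaces ethanol at C12 to form the γ-ylidenebutenolide. The C5=C6 geometry with C4 cis to C7 is the one that keeps a cis double bond in the bridged ten-membered ring.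

Step 21
Reactants: 32 silylene-protected butenolide
Product: 33 (1S,4R,5E,8S,10R)-13-acetoxy-1,4-epoxy-8,10-dihydroxygermacra-5,7(11)-dien-12,6-olide
Conditions: HF·pyridine, THF/pyridine, 0 °C
Reagents that add atoms: none
Why: Fluoride cleavage of the silylene under mildly acidic, non-nucleophilic conditions that leave the enol lactone, the allylic acetate and the ether bridge untouched.

Step 22
Reactants: 34 (R)-2-methylglycidol
Product: 36 (S)-2-methyloxirane-2-carboxylic acid, via epoxy aldehyde 35 (not isolated)
Conditions: RuCl3 (cat.), NaIO4, MeCN/EtOAc/H2O, 0 °C to rt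
Reagents that add atoms: water (O)
Why: RuO4-mediated oxidation of the primary alcohol through the aldehyde to the acid. The quaternary epoxide carbon cannot epimerise; the descriptor changes from R to S only because the CIP priorities change.

Step 23
Reactants: 33 diol butenolide; 36 (S)-2-methyloxirane-2-carboxylic acid
Product: 38 (1S,4R,5E,8S,10R)-13-acetoxy-1,4-epoxy-10-hydroxy-8-[(2S)-2-methyloxirane-2-carbonyloxy]germacra-5,7(11)-dien-12,6-olide (CNP0142137.1), via mixed anhydride 37 (not isolated)
Conditions: 2-methyl-6-nitrobenzoic anhydride, Et3N, DMAP (cat.), CH2Cl2, rt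
Reagents that add atoms: none
Why: Shiina esterification through the mixed anhydride; DMAP transfers the hindered epoxy acyl group to the secondary C8 hydroxyl, while the tertiary C10 hydroxyl is too hindered to react. No acid or strong nucleophile is present that would open the epoxide or the enol lactone.

## Compound list

1 | 2-methylfuran | Cc1ccco1 | starting material
2 | methyl 3-bromopropiolate | COC(=O)C#CBr | starting material
3 | rac-methyl 3-bromo-1-methyl-7-oxabicyclo[2.2.1]hepta-2,5-diene-2-carboxylate [(1R,4S) enantiomer drawn] | COC(=O)C1=C(Br)[C@H]2O[C@]1(C)C=C2 | intermediate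
4 | rac-methyl 3-methoxy-1-methyl-7-oxabicyclo[2.2.1]hepta-2,5-diene-2-carboxylate (not isolated) | COC(=O)C1=C(OC)[C@H]2O[C@]1(C)C=C2 | intermediate
5 | rac-methyl 3,3-dimethoxy-1-methyl-7-oxabicyclo[2.2.1]hept-5-ene-2-carboxylate (C2 epimers; exo ester drawn) | COC(=O)[C@@H]1[C@@]2(C)C=C[C@H](O2)C1(OC)OC | intermediate
6 | rac-methyl 3,3-dimethoxy-1-methyl-7-oxabicyclo[2.2.1]heptane-2-carboxylate | COC(=O)[C@@H]1[C@@]2(C)CC[C@H](O2)C1(OC)OC | intermediate
7 | rac-methyl 1-methyl-3-oxo-7-oxabicyclo[2.2.1]heptane-2-exo-carboxylate | COC(=O)[C@@H]1[C@@]2(C)CC[C@H](O2)C1=O | intermediate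
8 | methyl (1R,2R,4S)-1-methyl-3-oxo-7-oxabicyclo[2.2.1]heptane-2-carboxylate (single enantiomer) | COC(=O)[C@@H]1[C@@]2(C)CC[C@H](O2)C1=O | intermediate
9 | ethynyltrimethylsilane | C#C[Si](C)(C)C | starting material
10 | lithium (trimethylsilyl)acetylide (not isolated) | [Li]C#C[Si](C)(C)C | intermediate
11 | dichlorocerium (trimethylsilyl)acetylide (not isolated) | C[Si](C)(C)C#C[Ce](Cl)Cl | intermediate
12 | methyl (1R,4S)-3-endo-hydroxy-1-methyl-3-exo-[(trimethylsilyl)ethynyl]-7-oxabicyclo[2.2.1]heptane-2-exo-carboxylate | COC(=O)[C@@H]1[C@@]2(C)CC[C@H](O2)[C@]1(O)C#C[Si](C)(C)C | intermediate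
13 | methyl (1R,4S)-1-methyl-3-exo-[(trimethylsilyl)ethynyl]-3-endo-(trimethylsilyloxy)-7-oxabicyclo[2.2.1]heptane-2-exo-carboxylate | COC(=O)[C@@H]1[C@@]2(C)CC[C@H](O2)[C@]1(O[Si](C)(C)C)C#C[Si](C)(C)C | intermediate
14 | (1R,4S)-N-methoxy-N,1-dimethyl-3-exo-[(trimethylsilyl)ethynyl]-3-endo-(trimethylsilyloxy)-7-oxabicyclo[2.2.1]heptane-2-exo-carboxamide | CON(C)C(=O)[C@@H]1[C@@]2(C)CC[C@H](O2)[C@]1(O[Si](C)(C)C)C#C[Si](C)(C)C | intermediate
15 | 1-[(1R,4S)-1-methyl-3-exo-[(trimethylsilyl)ethynyl]-3-endo-(trimethylsilyloxy)-7-oxabicyclo[2.2.1]hept-2-exo-yl]ethanone | CC(=O)[C@@H]1[C@@]2(C)CC[C@H](O2)[C@]1(O[Si](C)(C)C)C#C[Si](C)(C)C | intermediate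
16 | lithium enolate of 15 at the methyl group (not isolated) | [Li+].C=C([O-])[C@@H]1[C@@]2(C)CC[C@H](O2)[C@]1(O[Si](C)(C)C)C#C[Si](C)(C)C | intermediate
17 | (1S,4R)-4-methyl-3-exo-[1-(triisopropylsilyloxy)vinyl]-2-exo-[(trimethylsilyl)ethynyl]-2-endo-(trimethylsilyloxy)-7-oxabicyclo[2.2.1]heptane | C=C(O[Si](C(C)C)(C(C)C)C(C)C)[C@@H]1[C@@]2(C)CC[C@H](O2)[C@]1(O[Si](C)(C)C)C#C[Si](C)(C)C | intermediate
18 | (1S,2R,3S,4R)-2-ethynyl-4-methyl-3-[1-(triisopropylsilyloxy)vinyl]-7-oxabicyclo[2.2.1]heptan-2-ol (2-exo-ethynyl, 3-exo-vinyl; key-step precursor) | C=C(O[Si](C(C)C)(C(C)C)C(C)C)[C@@H]1[C@@]2(C)CC[C@H](O2)[C@]1(O)C#C | intermediate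
19 | potassium alkoxide of 18 (not isolated) | [K+].C=C(O[Si](C(C)C)(C(C)C)C(C)C)[C@@H]1[C@@]2(C)CC[C@H](O2)[C@]1([O-])C#C | intermediate
20 | potassium allenolate (C10 enolate, C9=C8 allene; not isolated) | [K+].[O-]C1=C=CC/C(O[Si](C(C)C)(C(C)C)C(C)C)=C\[C@@]2(C)CC[C@@H]1O2 | intermediate
21 | (1S,3Z,6E,8R)-8-methyl-6-(triisopropylsilyloxy)-11-oxabicyclo[6.2.1]undeca-3,6-dien-2-one (key-step product) | O=C1/C=C\C/C(O[Si](C(C)C)(C(C)C)C(C)C)=C\[C@@]2(C)CC[C@@H]1O2 | intermediate
22 | (1S,4R,5E,8Z,10R)-1,4-epoxy-6-(triisopropylsilyloxy)-11,12,13-trinorgermacra-5,8-dien-10-ol | C[C@@]1(O)/C=C\C/C(O[Si](C(C)C)(C(C)C)C(C)C)=C\[C@@]2(C)CC[C@@H]1O2 | intermediate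
23 | (1S,4R,5E,8R,9R,10S)-1,4:8,9-diepoxy-6-(triisopropylsilyloxy)-11,12,13-trinorgermacr-5-en-10-ol | C[C@@]1(O)[C@@H]3O[C@@H]3C/C(O[Si](C(C)C)(C(C)C)C(C)C)=C\[C@@]2(C)CC[C@@H]1O2 | intermediate
24 | (1S,4R,5E,8S,10R)-1,4-epoxy-6-(triisopropylsilyloxy)-11,12,13-trinorgermacr-5-ene-8,10-diol | C[C@@]1(O)C[C@H](O)C/C(O[Si](C(C)C)(C(C)C)C(C)C)=C\[C@@]2(C)CC[C@@H]1O2 | intermediate
25 | (1S,4R,8S,10R)-1,4-epoxy-8,10-dihydroxy-11,12,13-trinorgermacran-6-one | C[C@@]1(O)C[C@H](O)CC(=O)C[C@@]2(C)CC[C@@H]1O2 | intermediate
26 | (1S,4R,8S,10R)-8,10-(di-tert-butylsilylenedioxy)-1,4-epoxy-11,12,13-trinorgermacran-6-one | C[C@@]1(O[Si](C(C)(C)C)(C(C)(C)C)O4)C[C@H]4CC(=O)C[C@@]2(C)CC[C@@H]1O2 | intermediate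
27 | ethyl bromopyruvate | CCOC(=O)C(=O)CBr | starting material
28 | ethyl 3-acetoxy-2-oxopropanoate | CCOC(=O)C(=O)COC(C)=O | intermediate
29 | lithium C6–C7 enolate of 26 (double-bond geometry not defined; not isolated) | [Li+].C[C@@]1(O[Si](C(C)(C)C)(C(C)(C)C)O4)C[C@H]4C=C([O-])C[C@@]2(C)CC[C@@H]1O2 | intermediate
30 | ethyl (1S,4R,8S,10R)-13-acetoxy-8,10-(di-tert-butylsilylenedioxy)-1,4-epoxy-11-hydroxy-6-oxogermacran-12-oate (C7 and C11 epimer mixture; centres left undefined) | C[C@@]1(O[Si](C(C)(C)C)(C(C)(C)C)O4)C[C@H]4C(C(O)(COC(C)=O)C(=O)OCC)C(=O)C[C@@]2(C)CC[C@@H]1O2 | intermediate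
31 | ethyl (1S,4R,8S,10R)-13-acetoxy-8,10-(di-tert-butylsilylenedioxy)-1,4-epoxy-6-oxogermacr-7(11)-en-12-oate (C7=C11 geometry undefined; not isolated) | C[C@@]1(O[Si](C(C)(C)C)(C(C)(C)C)O4)C[C@H]4C(=C(COC(C)=O)C(=O)OCC)C(=O)C[C@@]2(C)CC[C@@H]1O2 | intermediate
32 | (1S,4R,5E,8S,10R)-13-acetoxy-8,10-(di-tert-butylsilylenedioxy)-1,4-epoxygermacra-5,7(11)-dien-12,6-olide | CC(=O)OCC1=C2/C(=C\[C@@]3(C)CC[C@H](O3)[C@](C)(O[Si](C(C)(C)C)(C(C)(C)C)O5)C[C@@H]25)OC1=O | intermediate
33 | (1S,4R,5E,8S,10R)-13-acetoxy-1,4-epoxy-8,10-dihydroxygermacra-5,7(11)-dien-12,6-olide | CC(=O)OCC1=C2/C(=C\[C@@]3(C)CC[C@H](O3)[C@](C)(O)C[C@@H]2O)OC1=O | intermediate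
34 | (R)-2-methylglycidol [(R)-(2-methyloxiran-2-yl)methanol] | C[C@@]1(CO)CO1 | starting material
35 | (S)-2-methyloxirane-2-carbaldehyde (not isolated) | C[C@@]1(C=O)CO1 | intermediate
36 | (S)-2-methyloxirane-2-carboxylic acid | C[C@@]1(C(=O)O)CO1 | intermediate
37 | (S)-2-methyloxirane-2-carboxylic 2-methyl-6-nitrobenzoic anhydride (not isolated) | C[C@@]1(C(=O)OC(=O)c2c(C)cccc2[N+](=O)[O-])CO1 | intermediate
38 | (1S,4R,5E,8S,10R)-13-acetoxy-1,4-epoxy-10-hydroxy-8-[(2S)-2-methyloxirane-2-carbonyloxy]germacra-5,7(11)-dien-12,6-olide (CNP0142137.1) | CC(=O)OCC1=C2/C(=C\[C@@]3(C)CC[C@H](O3)[C@](C)(O)C[C@@H]2OC(=O)[C@]2(C)CO2)OC1=O | target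

## Step count and least certain steps

Total: 23 steps. Longest linear sequence: 21 steps (steps 1–17, 19–21 and 23; steps 18 and 22 are one-step side branches).

Step 12 (key step). The most likely failure is fragmentation of the propargylic alkoxide (loss of acetylide or an ene-type cleavage) or migration of the silyl group from the enol oxygen to the alkoxide, both of which are also alkoxide-driven and could outrun the [3,3] shift if the boat array is slow to form. The fallback removes the alkoxide altogether and sets out from 18. N-(trimethylsilyl)imidazole would convert it into the O-trimethylsilyl ether F1. Heating F1 in toluene or o-xylene (110–140 °C, base-washed glassware) should bring about the neutral siloxy-Cope rearrangement to the cyclic silyloxyallene F2. Cold K2CO3/MeOH would cleave the allenyl trimethylsilyl ether in preference to the hindered enol ether and tautomerise the product to the enone, so the route is rejoined at 21.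

Step 19. Deprotonation could occur at C5 instead of C7, or the C7 enolate could expel the C8 oxygen, because the kinetic preference rests only on the steric difference between two β-oxygenated methylenes. The fallback sets out from 26. 1,1-Dimethylhydrazine (AcOH cat., EtOH, 60 °C) would give the N,N-dimethylhydrazone F3, whose lithium azaenolate forms at the less hindered α-carbon with higher fidelity than a ketone enolate. Addition to 28 at −78 °C would give the hydrazone aldol adduct F4, and mild hydrolysis (aqueous oxalic acid or CuCl2, THF/H2O) returns the route to 30.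

Step 20. Under hot acid the C8 oxygen could be eliminated or the ether bridge could open through the C5 enol before the lactone closes, and ester exchange by an enol is slow. The fallback closes the lactone from a free acid under non-acidic conditions and sets out from 26. The enolate of 26 would be added to tert-butyl 3-acetoxy-2-oxopropanoate F5 (made like 28 from tert-butyl bromopyruvate) to give the tert-butyl aldol adduct F6. SOCl2/pyridine at 0 °C would dehydrate it to the alkylidene keto ester F7, and brief treatment with CF3CO2H in CH2Cl2 at 0 °C would release the keto acid F8. Ac2O/NaOAc (or a carbodiimide) then closes the enol lactone, which rejoins the route at 32.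

Step 14. The electrophilic vanadium peroxide could oxidise the electron-rich silyl enol ether, or the macrocycle could present the wrong alkene face to the bound oxidant. The fallback uses a nucleophilic oxidant before the methyl group is added and sets out from 21. t-BuOOH with DBU (Weitz–Scheffer epoxidation, to which the enol ether is inert) would give the 8,9-epoxy ketone F9. Chelation-controlled addition of MeMgBr as in step 13 then leads to 23, provided the peroxide attacks the same outer face of the enone.

Step 5. No panel enzyme may discriminate the two bridgehead-enantiomeric ketones well enough, or the hit may consume the wanted enantiomer. The fallback resolves a secondary alcohol instead and sets out from 7. NaBH4 in MeOH at −20 °C would give the racemic endo hydroxy ester F10. Candida antarctica lipase B with vinyl acetate in MTBE would acetylate one enantiomer. The (1R,4S) hydroxy ester F11 is collected either unreacted or, if it is the enantiomer that reacts, as its acetate F12, which K2CO3/MeOH returns to F11. Dess–Martin periodinane then oxidises F11 back to the ketone, rejoining the route at 8.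

## Further compounds

F1 | step 12 | (1S,2R,3S,4R)-2-ethynyl-4-methyl-3-[1-(triisopropylsilyloxy)vinyl]-2-(trimethylsilyloxy)-7-oxabicyclo[2.2.1]heptane | C=C(O[Si](C(C)C)(C(C)C)C(C)C)[C@@H]1[C@@]2(C)CC[C@H](O2)[C@]1(O[Si](C)(C)C)C#C
F2 | step 12 | cyclic silyloxyallene: 10-(trimethylsilyloxy)-6-(triisopropylsilyloxy)-1,4-epoxy-11,12,13-trinorgermacra-5,8,9-triene | C[Si](C)(C)OC1=C=CC/C(O[Si](C(C)C)(C(C)C)C(C)C)=C\[C@@]2(C)CC[C@@H]1O2
F3 | step 19 | N,N-dimethylhydrazone of 26 | C[C@@]1(O[Si](C(C)(C)C)(C(C)(C)C)O4)C[C@H]4CC(=NN(C)C)C[C@@]2(C)CC[C@@H]1O2
F4 | step 19 | N,N-dimethylhydrazone of 30 (C7 and C11 epimer mixture) | C[C@@]1(O[Si](C(C)(C)C)(C(C)(C)C)O4)C[C@H]4C(C(O)(COC(C)=O)C(=O)OCC)C(=NN(C)C)C[C@@]2(C)CC[C@@H]1O2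
F5 | step 20 | tert-butyl 3-acetoxy-2-oxopropanoate | CC(=O)OCC(=O)C(=O)OC(C)(C)C
F6 | step 20 | tert-butyl ester analogue of 30 (C7 and C11 epimer mixture) | C[C@@]1(O[Si](C(C)(C)C)(C(C)(C)C)O4)C[C@H]4C(C(O)(COC(C)=O)C(=O)OC(C)(C)C)C(=O)C[C@@]2(C)CC[C@@H]1O2
F7 | step 20 | tert-butyl ester analogue of 31 | C[C@@]1(O[Si](C(C)(C)C)(C(C)(C)C)O4)C[C@H]4C(=C(COC(C)=O)C(=O)OC(C)(C)C)C(=O)C[C@@]2(C)CC[C@@H]1O2
F8 | step 20 | (1S,4R,8S,10R)-13-acetoxy-8,10-(di-tert-butylsilylenedioxy)-1,4-epoxy-6-oxogermacr-7(11)-en-12-oic acid | C[C@@]1(O[Si](C(C)(C)C)(C(C)(C)C)O4)C[C@H]4C(=C(COC(C)=O)C(=O)O)C(=O)C[C@@]2(C)CC[C@@H]1O2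
F9 | step 14 | 8,9-epoxide of 21 (epoxide carbons as in 23) | O=C1[C@@H]3O[C@@H]3C/C(O[Si](C(C)C)(C(C)C)C(C)C)=C\[C@@]2(C)CC[C@@H]1O2
F10 | step 5 | rac-methyl 3-endo-hydroxy-1-methyl-7-oxabicyclo[2.2.1]heptane-2-exo-carboxylate [(1R,4S) enantiomer drawn] | COC(=O)[C@@H]1[C@@]2(C)CC[C@H](O2)[C@H]1O
F11 | step 5 | methyl (1R,4S)-3-endo-hydroxy-1-methyl-7-oxabicyclo[2.2.1]heptane-2-exo-carboxylate (single enantiomer) | COC(=O)[C@@H]1[C@@]2(C)CC[C@H](O2)[C@H]1O
F12 | step 5 | methyl (1R,4S)-3-endo-acetoxy-1-methyl-7-oxabicyclo[2.2.1]heptane-2-exo-carboxylate | COC(=O)[C@@H]1[C@@]2(C)CC[C@H](O2)[C@H]1OC(C)=O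
A1 | alternative 1 | diazoketone with lactate-derived ether (insertion precursor) | [N-]=[N+]=CC(=O)[C@H](O[C@@H](C)COCc1ccccc1)[C@](C)(O[Si](CC)(CC)CC)COC(=O)C(C)(C)C
A2 | alternative 1 | cis-2,5-disubstituted 5-methyltetrahydrofuran-3-one | c1ccccc1COC[C@@]2(C)CC(=O)[C@H](O2)[C@](C)(O[Si](CC)(CC)CC)COC(=O)C(C)(C)C
A3 | alternative 2 | acyclic vinyl iodide enal | O=C/C=C(\C)CC[C@H]1O[C@]1(C)C[C@H](O[Si](C)(C)C(C)(C)C)/C(I)=C(\COC(C)=O)C(=O)OC
A4 | alternative 2 | 1,10-epoxygermacra-4,7(11)-dien-6-ol 12-methyl ester | O[C@@H]1/C=C(\C)CC[C@H]2O[C@]2(C)C[C@H](O[Si](C)(C)C(C)(C)C)/C1=C(\COC(C)=O)C(=O)OC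
A5 | alternative 3 | furyl aldoxime with isopropenyl tetrahydrofuran | CC(=O)OCc1c(C=NO)c(C[C@@]2(C)CC[C@H](O2)C(C)=C)oc1[Si](C)(C)C
A6 | alternative 3 | furan-fused macrocyclic isoxazoline | CC(=O)OCc1c2c(C[C@@]3(C)CC[C@H](O3)[C@@]4(C)CC2=NO4)oc1[Si](C)(C)C
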